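At 15 min a reading shows where the material has gone, so I turned the question round: what would the runs have to show for gamma to end otherwise?

| flask | substrate | temperature | remark | time |
|---|---|---|---|---|
| south | 0.14 M | 116 °C | run made earlier |  |
| north-east | 0.22 M | 130 °C | run made earlier |  |
| gamma | 0.10 M | 135 °C |  | 15 min |
| theta | 0.10 M | 110 °C |  | 15 min |

| run | time / min | substrate / % | target / % | intermediate / % | isomer of the product / % |
|---|---|---|---|---|---|
| south | 0.833 | 86.3 | 0 | 14.6 | 0 |
| south | 2.50 | 62.9 | 0.7 | 35.1 | 1.1 |
| south | 4.00 | 46.2 | 4.2 | 46.2 | 4.0 |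
| south | 6.00 | 31.1 | 6.2 | 53.6 | 9.8 |
| south | 10.0 | 13.5 | 9.0 | 54.0 | 21.2 |
| south | 12.0 | 9.1 | 8.4 | 51.6 | 28.5 |
| south | 15.0 | 7.0 | 7.6 | 46.9 | 40.0 |
| north-east | 0.500 | 69.2 | 2.4 | 29.3 | 0.4 |
| north-east | 0.667 | 62.3 | 2.4 | 35.5 | 2.3 |
| north-east | 1.00 | 48.1 | 3.1 | 46.2 | 3.9 |
| north-east | 1.33 | 38.3 | 3.7 | 53.6 | 4.3 |
| north-east | 2.00 | 25.0 | 7.4 | 59.7 | 11.1 |
| north-east | 4.00 | 7.8 | 9.8 | 54.6 | 30.5 |
| north-east | 6.00 | 1.3 | 11.9 | 37.5 | 51.7 |

(each reading ± 1 percentage point)

- which of these there is most of at the end, counted by the substrate in it, gamma (isomer of the product / intermediate / substrate / target)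
- which of these there is most of at the end, counted by the substrate in it, theta (isomer of the product / intermediate / substrate / target)
- the largest of these amounts at the end, in percent of the substrate charged, gamma
- the largest of these amounts at the end, in percent of the substrate charged, theta

- a reading or a percentage of target counts all its forms, free or not

Gamma is hotter than both runs. In north-east, at 130 °C, substrate was down to 1.3% by 6.00 min, and intermediate had fallen from 59.7% at 2.00 min to 37.5%, so I took target and isomer to be the pair that mattered in gamma at 15 min. The split of that pair is then what counts. I named it the isomer's share, isomer divided by isomer plus target 81.3%, as read at the last north-east reading, with its scatter. For target to lead in gamma, this share would have to drop under 0.5. For isomer to reach the forecast's value, it would have to rise to 96%, so that target's part fell from 18.7% to 4.00%. South's last reading gives a share of 84.0%, so I reckoned on isomer leading gamma at about 81.3%.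

The forecast named isomer of the product at 96% for gamma, “unless a target–isomer equilibrium exists”, and intermediate at 53% for theta.

Gamma gave isomer of the product at 84.2%, and theta gave intermediate at 53.2%.

    substrate → intermediate (k = 0.00171 /s, Ea = 125 kJ/mol)
    intermediate → target (k = 7.23 × 10⁻⁴ /s, Ea = 100 kJ/mol)
    crystals ⇌ target, rate k3*(cs3 - [target]) while solid is left; crystals form when [target] > cs3 (solubility = 0.0660 M, k = 0.0400 /s)
    target ⇌ isomer of the product (K = 24.0, k = 0.00439 /s, Ea = 119 kJ/mol, ΔH = −72.0 kJ/mol)
    (constants at 110 °C)

Gamma's target stood at 14.2% at the time of reading and at 14.3% at 150 min, and the share went from 85.6% to 85.7%. The step between target and isomer runs both ways, which is thermodynamic control of the pair in gamma. Theta, with gamma's charge and time at 110 °C, kept 53.2% of intermediate against gamma's 1.58%, and the difference in temperature is the main reason; that left nearly all of gamma's charge in target and isomer. The neighbour is theta read at 25 min, where target and isomer hold 47.1%, so the share 81.3% gives 38.3% of isomer. The computed amount is 37.8%, though theta's share later reaches 96.0% at 150 min.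

The numbers in the tables are simulated on assumed constants.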